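**Retrosynthetic overview**
1. Pyran ring (formed last): the C1 hydroxyl closes onto the C3 ketone of a monocyclic 2-ene-1,5-dione, then vinylogous loss of water.
2. Carbocycle (formed first, same flask): 6-exo-dig Michael addition of the C6 methyl-ketone enolate (C5) to the ynone carbon C4a.
3. Ynone: carbonylative Sonogashira union (C3–C4 and C3–C1') of a core alkyne, CO and a side-chain E-vinyl iodide.
4. Core alkyne: C7 by chelate-controlled acetyl-anion addition to a lactol; the C8a–C4a bond by visible-light decarboxylative alkynylation of a hydroxy lactone acid made from dimethyl (R)-malate and formaldehyde.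
5. Side chain: D-allo-isoleucine → α-hydroxy acid → methyl ketone → chelate-controlled ethynylation → hydrozirconation/iodination.

Assumption: dimethyl (R)-malate and D-allo-isoleucine are taken as inexpensive catalogue chiral-pool compounds; atoms are numbered as in the target (C1, O2, C3, C4, C4a, C5 to C8, C8a; primes for the side chain).

**Route**

Step 1
Reactants: 1 dimethyl (R)-malate
Product: 4 (3S,4R)-4-hydroxy-5-oxooxolane-3-carboxylic acid, via aldol diester 2 (not isolated), via lactone ester 3 (not isolated)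
Conditions: LiN(iPr)2 (2.2 equiv), THF, −78 → −20 °C; CH2O (gas, from cracked paraformaldehyde), −78 °C; then 3 M HCl, 70 °C
Reagents that add atoms: formaldehyde (C=O); water (O)
Why: Fráter–Seebach aldol, in which the alkoxide/ester-enolate dianion adds formaldehyde anti to the alkoxide, the new primary alcohol lactonises onto the α-hydroxy ester (the only five-membered option) and aqueous acid hydrolyses the remaining methyl ester while the γ-lactone persists; C8 is the untouched malate carbinol and the C8a configuration (trans major) is provisional because step 2 erases it.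

Step 2
Reactants: 4 (3S,4R)-4-hydroxy-5-oxooxolane-3-carboxylic acid
Product: 6 (3R,4S)-4-ethynyl-3-hydroxyoxolan-2-one, via silylalkyne lactone 5 (not isolated)
Conditions: TMS-EBX (1.5 equiv), 4CzIPN (2 mol %), CsO2CPh (1.5 equiv), MeCN, blue LEDs (455 nm), 25 °C; then Bu4NF/AcOH (1:1), THF, 0 °C
Reagents that add atoms: 1-[(trimethylsilyl)ethynyl]-1,2-benziodoxol-3(1H)-one, TMS-EBX (C[Si](C)(C)C#CI1OC(=O)c2ccccc12)
Why: Proposed new method: photoredox decarboxylative alkynylation is established for α-amino, α-alkoxy and simple alkyl acids but has not been run on a hydroxyparaconic acid, where it must work beside a free α-hydroxyl and override the configuration of the carboxyl-bearing ring carbon; excited 4CzIPN oxidises the cesium carboxylate, loss of CO2 gives a planar nucleophilic secondary radical at C8a (β, not α, to the lactone carbonyl), this adds to the iodine-bound alkyne carbon of TMS-EBX on the ring face anti to the neighbouring C8 hydroxyl (trans product from either acid epimer), β-scission releases the 2-iodobenzoyloxy radical that reoxidises the reduced dye, and buffered fluoride then cleaves the C–Si bond; closest known reaction type: photocatalytic decarboxylative alkynylation of carboxylic acids with ethynylbenziodoxolones.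

Step 3
Reactants: 6 (3R,4S)-4-ethynyl-3-hydroxyoxolan-2-one
Product: 7 (3R,4S)-4-ethynyl-2-methyloxolane-2,3-diol (anomeric mixture, in equilibrium with the open hydroxy ketone)
Conditions: MeLi (3.1 equiv), THF, −78 °C; AcOH, −78 °C
Reagents that add atoms: methyllithium ([Li]C)
Why: Mono-addition of an organolithium to a γ-lactone, in which two equivalents deprotonate the hydroxyl and the alkyne C–H, the third adds to the carbonyl, and the tetrahedral lithium hemiketalate is stable at −78 °C so no second addition occurs; no retained stereocentre is formed and the α-alkoxide protects C8–H from enolisation.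

Step 4
Reactants: 7 (3R,4S)-4-ethynyl-2-methyloxolane-2,3-diol
Product: 9 (3S,4R,5S)-3,4-dihydroxy-5-(hydroxymethyl)-3-methylhept-6-yn-2-one, via enol ether adduct 8 (not isolated)
Conditions: CH2=C(OEt)MgBr (5 equiv; from ethyl vinyl ether, t-BuLi, then MgBr2·OEt2), THF, −78 → 0 °C; then 1 M HCl, 0 °C
Reagents that add atoms: (1-ethoxyvinyl)magnesium bromide (CCOC(=C)[Mg]Br); water (O)
Why: Cram chelate-controlled addition of an acetyl-anion equivalent, in which the ring-opened keto alkoxide holds the C7 carbonyl and the C8 alkoxide on magnesium in a five-membered chelate and the nucleophile enters on the face of C8–H, anti to the C8a substituent, setting C7 as S (threo to C8); dilute acid then hydrolyses the enol ether to the methyl ketone.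

Step 5
Reactants: 9 (3S,4R,5S)-3,4-dihydroxy-5-(hydroxymethyl)-3-methylhept-6-yn-2-one
Product: 10 (3S,4R,5S)-3-methyl-3,4-bis(trimethylsilyloxy)-5-[(trimethylsilyloxy)methyl]hept-6-yn-2-one
Conditions: N-(trimethylsilyl)imidazole (4 equiv), CH2Cl2, 0 → 25 °C
Reagents that add atoms: N-(trimethylsilyl)imidazole (C[Si](C)(C)n1ccnc1)
Why: O-Silylation with a silylimidazole covers all three hydroxyls, including the tertiary C7 hydroxyl that would otherwise add 5-exo to the later ynone, without enolising the methyl ketone or touching the alkyne C–H; no stereocentre is formed.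

Step 6
Reactants: 11 D-allo-isoleucine, (2R,3S)-2-amino-3-methylpentanoic acid
Product: 12 (2R,3S)-2-hydroxy-3-methylpentanoic acid
Conditions: NaNO2, 1 M H2SO4, 0 → 25 °C
Reagents that add atoms: water (O)
Why: Diazotisation of an α-amino acid, in which the carboxylate displaces N2 to give an α-lactone that water reopens, so two inversions give the 2R hydroxy acid with net retention; C3 is untouched.

Step 7
Reactants: 12 (2R,3S)-2-hydroxy-3-methylpentanoic acid
Product: 13 (3R,4S)-3-hydroxy-4-methylhexan-2-one
Conditions: MeLi (3.3 equiv), THF, 0 → 25 °C; inverse quench into 1 M HCl, 0 °C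
Reagents that add atoms: methyllithium ([Li]C)
Why: Methyl ketone synthesis from a lithium carboxylate, in which the dilithium gem-diolate survives until the inverse acidic quench (no over-addition) and the adjacent alkoxide protects C3–H, so both stereocentres are kept.

Step 8
Reactants: 13 (3R,4S)-3-hydroxy-4-methylhexan-2-one
Product: 14 (3R,4R,5S)-3,5-dimethylhept-1-yne-3,4-diol
Conditions: HC≡CMgBr (3 equiv), THF, −78 → 0 °C; aq NH4Cl
Reagents that add atoms: ethynylmagnesium bromide (C#C[Mg]Br)
Why: Cram chelate-controlled Grignard addition to an α-hydroxy ketone, in which the magnesium alkoxide and the carbonyl form a five-membered chelate and the acetylide attacks anti to the sec-butyl group, setting C3' as R (threo diol).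

Step 9
Reactants: 14 (3R,4R,5S)-3,5-dimethylhept-1-yne-3,4-diol
Product: 15 (3R,4R,5S)-3,5-dimethyl-3,4-bis(trimethylsilyloxy)hept-1-yne
Conditions: N-(trimethylsilyl)imidazole (3 equiv), CH2Cl2, 25 °C
Reagents that add atoms: N-(trimethylsilyl)imidazole (C[Si](C)(C)n1ccnc1)
Why: O-Silylation of the secondary and tertiary hydroxyls removes acidic protons before hydrozirconation and the later enolate step; no stereocentre is formed.

Step 10
Reactants: 15 (3R,4R,5S)-3,5-dimethyl-3,4-bis(trimethylsilyloxy)hept-1-yne
Product: 17 (1E,3R,4R,5S)-1-iodo-3,5-dimethyl-3,4-bis(trimethylsilyloxy)hept-1-ene, via alkenylzirconocene 16 (not isolated)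
Conditions: Cp2Zr(H)Cl (1.3 equiv), THF, 25 °C; then I2, 0 °C
Reagents that add atoms: iodine (II)
Why: Schwartz hydrozirconation followed by iodinolysis, in which syn addition of Zr–H places zirconium on the terminal carbon and iodine cleaves the C–Zr bond with retention, giving only the E vinyl iodide.

Step 11
Reactants: 10 (3S,4R,5S)-3-methyl-3,4-bis(trimethylsilyloxy)-5-[(trimethylsilyloxy)methyl]hept-6-yn-2-one; 17 (1E,3R,4R,5S)-1-iodo-3,5-dimethyl-3,4-bis(trimethylsilyloxy)hept-1-ene
Product: 18 (3S,4R,5S,9E,11R,12R,13S)-3,11,13-trimethyl-3,4,11,12-tetrakis(trimethylsilyloxy)-5-[(trimethylsilyloxy)methyl]pentadec-9-en-6-yne-2,8-dione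
Conditions: PdCl2(PPh3)2 (5 mol %), CuI (2 mol %), CO (1 atm), Et3N, THF, 25 °C
Reagents that add atoms: carbon monoxide ([C-]#[O+])
Why: Carbonylative Sonogashira coupling, in which the vinyl iodide adds oxidatively to zerovalent palladium formed in situ, CO inserts to give the acylpalladium species and the copper acetylide of 10 couples with it, giving the alkynyl vinyl ketone with retention of the E geometry; no stereocentre is formed.

Step 12
Reactants: 18 (3S,4R,5S,9E,11R,12R,13S)-3,11,13-trimethyl-3,4,11,12-tetrakis(trimethylsilyloxy)-5-[(trimethylsilyloxy)methyl]pentadec-9-en-6-yne-2,8-dione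
Product: 21 (7S,8R,8aS)-3-[(1E,3R,4R,5S)-3,4-dihydroxy-3,5-dimethylhept-1-en-1-yl]-7,8-dihydroxy-7-methyl-1,7,8,8a-tetrahydro-6H-isochromen-6-one, via silylated Michael adduct 19 (not isolated), via desilylated enedione 20 (not isolated)
Conditions: LiN(SiMe3)2 (1.1 equiv), THF, −78 → −40 °C; AcOH; then CSA (0.3 equiv), MeOH, 0 → 25 °C
Reagents that add atoms: none
Why: Intramolecular Michael addition followed by cyclodehydration, in which kinetic deprotonation at C5 (the only enolisable position of the methyl ketone) gives a lithium enolate that closes the carbocycle 6-exo-dig onto the ynone β-carbon C4a, and acidic methanol then removes the five silyl groups, moves the enedione into conjugation with C6, lets the C1 hydroxyl form the six-membered hemiketal at C3 and drives vinylogous loss of water to the dienone enol ether, with C7, C8 and C8a untouched.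

**Compound list**

1 | dimethyl (R)-malate | COC(=O)[C@H](O)CC(=O)OC | starting material
2 | dimethyl (2R,3S)-2-hydroxy-3-(hydroxymethyl)butanedioate | COC(=O)[C@H](O)[C@H](CO)C(=O)OC | intermediate
3 | methyl (3S,4R)-4-hydroxy-5-oxooxolane-3-carboxylate | O=C1[C@H](O)[C@H](CO1)C(=O)OC | intermediate
4 | (3S,4R)-4-hydroxy-5-oxooxolane-3-carboxylic acid | O=C1[C@H](O)[C@H](CO1)C(=O)O | intermediate
5 | (3R,4S)-3-hydroxy-4-[(trimethylsilyl)ethynyl]oxolan-2-one | O=C1[C@H](O)[C@H](CO1)C#C[Si](C)(C)C | intermediate
6 | (3R,4S)-4-ethynyl-3-hydroxyoxolan-2-one | O=C1[C@H](O)[C@H](CO1)C#C | intermediate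
7 | (3R,4S)-4-ethynyl-2-methyloxolane-2,3-diol (anomeric mixture) | CC1(O)[C@H](O)[C@H](CO1)C#C | intermediate
8 | (3S,4R,5S)-2-ethoxy-5-(hydroxymethyl)-3-methylhept-1-en-6-yne-3,4-diol | C=C(OCC)[C@@](C)(O)[C@H](O)[C@H](CO)C#C | intermediate
9 | (3S,4R,5S)-3,4-dihydroxy-5-(hydroxymethyl)-3-methylhept-6-yn-2-one | CC(=O)[C@@](C)(O)[C@H](O)[C@H](CO)C#C | intermediate
10 | (3S,4R,5S)-3-methyl-3,4-bis(trimethylsilyloxy)-5-[(trimethylsilyloxy)methyl]hept-6-yn-2-one | CC(=O)[C@@](C)(O[Si](C)(C)C)[C@H](O[Si](C)(C)C)[C@H](CO[Si](C)(C)C)C#C | intermediate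
11 | D-allo-isoleucine, (2R,3S)-2-amino-3-methylpentanoic acid | CC[C@H](C)[C@@H](N)C(=O)O | starting material
12 | (2R,3S)-2-hydroxy-3-methylpentanoic acid | CC[C@H](C)[C@@H](O)C(=O)O | intermediate
13 | (3R,4S)-3-hydroxy-4-methylhexan-2-one | CC[C@H](C)[C@@H](O)C(C)=O | intermediate
14 | (3R,4R,5S)-3,5-dimethylhept-1-yne-3,4-diol | CC[C@H](C)[C@@H](O)[C@](C)(O)C#C | intermediate
15 | (3R,4R,5S)-3,5-dimethyl-3,4-bis(trimethylsilyloxy)hept-1-yne | CC[C@H](C)[C@@H](O[Si](C)(C)C)[C@](C)(O[Si](C)(C)C)C#C | intermediate
16 | chlorobis(cyclopentadienyl)[(1E,3R,4R,5S)-3,5-dimethyl-3,4-bis(trimethylsilyloxy)hept-1-en-1-yl]zirconium | CC[C@H](C)[C@@H](O[Si](C)(C)C)[C@](C)(O[Si](C)(C)C)/C=C/[Zr](Cl)(C1C=CC=C1)C1C=CC=C1 | intermediate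
17 | (1E,3R,4R,5S)-1-iodo-3,5-dimethyl-3,4-bis(trimethylsilyloxy)hept-1-ene | CC[C@H](C)[C@@H](O[Si](C)(C)C)[C@](C)(O[Si](C)(C)C)/C=C/I | intermediate
18 | (3S,4R,5S,9E,11R,12R,13S)-3,11,13-trimethyl-3,4,11,12-tetrakis(trimethylsilyloxy)-5-[(trimethylsilyloxy)methyl]pentadec-9-en-6-yne-2,8-dione | CC(=O)[C@@](C)(O[Si](C)(C)C)[C@H](O[Si](C)(C)C)[C@H](CO[Si](C)(C)C)C#CC(=O)/C=C/[C@@](C)(O[Si](C)(C)C)[C@H](O[Si](C)(C)C)[C@@H](C)CC | intermediate
19 | (2S,3R,4S)-2-methyl-5-[(3E,5R,6R,7S)-5,7-dimethyl-2-oxo-5,6-bis(trimethylsilyloxy)non-3-en-1-ylidene]-2,3-bis(trimethylsilyloxy)-4-[(trimethylsilyloxy)methyl]cyclohexan-1-one (exocyclic C=C as E/Z mixture) | C[C@]1(O[Si](C)(C)C)[C@H](O[Si](C)(C)C)[C@H](CO[Si](C)(C)C)C(=CC(=O)/C=C/[C@@](C)(O[Si](C)(C)C)[C@H](O[Si](C)(C)C)[C@@H](C)CC)CC1=O | intermediate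
20 | (2S,3R,4S)-5-[(3E,5R,6R,7S)-5,6-dihydroxy-5,7-dimethyl-2-oxonon-3-en-1-ylidene]-2,3-dihydroxy-4-(hydroxymethyl)-2-methylcyclohexan-1-one (exocyclic C=C as E/Z mixture) | C[C@]1(O)[C@H](O)[C@H](CO)C(=CC(=O)/C=C/[C@@](C)(O)[C@H](O)[C@@H](C)CC)CC1=O | intermediate
21 | (7S,8R,8aS)-3-[(1E,3R,4R,5S)-3,4-dihydroxy-3,5-dimethylhept-1-en-1-yl]-7,8-dihydroxy-7-methyl-1,7,8,8a-tetrahydro-6H-isochromen-6-one | CC[C@H](C)[C@@H](O)[C@](C)(O)/C=C/C1=CC2=CC(=O)[C@@](C)(O)[C@H](O)[C@@H]2CO1 | target

**Step count and risks**

Total steps: 12. Longest linear sequence: 7 steps (steps 1, 2, 3, 4, 5, 11, 12; the side-chain branch, steps 6 to 10 then 11 and 12, is also 7).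

Step 2 (the proposed new photochemical alkynylation) is the most likely to fail, through low trans selectivity next to the small free hydroxyl or poor oxidation of the unactivated carboxylate. The fallback uses known thermal chemistry, sets out from 4 and comes back at 6. Silylation of 4 with TBSCl/imidazole (aqueous work-up cleaves the silyl ester) gives the silyl ether acid F1, and N-hydroxyphthalimide with DIC converts it into the redox-active ester F2. Decarboxylative alkynylation of F2 with HC≡CZnCl under NiCl2·6H2O/2,2'-bipyridine catalysis, which enters trans to the bulky silyl ether, gives the protected ethynyl lactone F3. HF·pyridine then frees the hydroxyl to give 6.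

Step 11 (three-component carbonylative coupling of two advanced fragments) may give the direct, CO-free enyne or alkyne homocoupling. The fallback sets out from 17 and 10 and comes back at 18. Iodine–lithium exchange of 17 (t-BuLi, Et2O, −78 °C) and a CO2 quench give the E-enoic acid F4. 1-Chloro-N,N,2-trimethylpropenylamine converts it under neutral conditions into the acid chloride F5. An acyl Sonogashira coupling of F5 with alkyne 10 (PdCl2(PPh3)2, CuI, Et3N) then gives 18, so the carbonyl carbon is brought in as CO2 through an organolithium, not by CO insertion at palladium.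

Step 12 (enolate Michael closure and cyclodehydration) may suffer from γ-deprotonation at C8a (epimerisation or loss of the C1 silyloxy group) under the lithium amide. The fallback sets out from 18 and comes back at 19. Soft enolisation (TMSOTf, Et3N, CH2Cl2, −78 °C) gives the silyl enol ether F6. This closes the carbocycle by an intramolecular Mukaiyama–Michael addition to the ynone under catalytic TMSOTf at −78 °C, with no strong base present. Mild aqueous work-up gives 19, which is taken through the same acidic methanol treatment to 21.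

**Further compounds**

F1 | step 2 | (3S,4R)-4-[(tert-butyldimethylsilyl)oxy]-5-oxooxolane-3-carboxylic acid | O=C1[C@H](O[Si](C)(C)C(C)(C)C)[C@H](CO1)C(=O)O
F2 | step 2 | 1,3-dioxoisoindolin-2-yl (3S,4R)-4-[(tert-butyldimethylsilyl)oxy]-5-oxooxolane-3-carboxylate | O=C1[C@H](O[Si](C)(C)C(C)(C)C)[C@H](CO1)C(=O)ON1C(=O)c2ccccc2C1=O
F3 | step 2 | (3R,4S)-3-[(tert-butyldimethylsilyl)oxy]-4-ethynyloxolan-2-one | O=C1[C@H](O[Si](C)(C)C(C)(C)C)[C@H](CO1)C#C
F4 | step 11 | (2E,4R,5R,6S)-4,6-dimethyl-4,5-bis(trimethylsilyloxy)oct-2-enoic acid | CC[C@H](C)[C@@H](O[Si](C)(C)C)[C@](C)(O[Si](C)(C)C)/C=C/C(=O)O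
F5 | step 11 | (2E,4R,5R,6S)-4,6-dimethyl-4,5-bis(trimethylsilyloxy)oct-2-enoyl chloride | CC[C@H](C)[C@@H](O[Si](C)(C)C)[C@](C)(O[Si](C)(C)C)/C=C/C(=O)Cl
F6 | step 12 | (3S,4R,5S,9E,11R,12R,13S)-3,11,13-trimethyl-2,3,4,11,12-pentakis(trimethylsilyloxy)-5-[(trimethylsilyloxy)methyl]pentadeca-1,9-dien-6-yn-8-one | C=C(O[Si](C)(C)C)[C@@](C)(O[Si](C)(C)C)[C@H](O[Si](C)(C)C)[C@H](CO[Si](C)(C)C)C#CC(=O)/C=C/[C@@](C)(O[Si](C)(C)C)[C@H](O[Si](C)(C)C)[C@@H](C)CC
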